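**Retrosynthetic overview**

1. The C-9 stereocentre and the C-7/C-8 alkene come from kinetic α-protonation of the dienolate of a Δ8 lactol; the lactol comes from a C-11→O-1 γ-lactone, the side chain from a CH2CHO group (Wittig, then MeMgBr), and C-5 from hydrogenation.
2. Ring B is formed last, by an intramolecular Diels–Alder reaction of a ring A 2-methyl-1-vinylcyclohexene whose C-1 oxygen carries a methyl acetylenedicarboxylate tether; this sets quaternary C-10, fixes the regiochemistry and differentiates C-11 from C-12.
3. The diene comes from a β-chloro α-quaternary ketone (enol triflate, Stille coupling), itself made by a chloronium-induced 1,2-allyl shift of a tertiary allylic alcohol, which sets C-3 and C-4 together.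
4. The tertiary alcohol comes from hydroxyl-directed allylation of 5-hydroxy-2,6-dimethylcyclohex-2-enone, made from (S)-(+)-carvone by α′-methylation and Criegee degradation of the isopropenyl group; the carvone stereocentre becomes C-1 and relays every other centre.
5. Ring order: ring A is bought (the carvone ring); ring B is made by the cycloaddition.

**Conventions and assumptions**

- Drimane-type numbering is used from compound 10 on: C-1 carbinol, C-3 CHCl, C-4 quaternary, C-5/C-10 ring fusion, C-8 ester-bearing, C-9 formyl-bearing, C-11 formyl/lactone carbon, C-12 ester carbon; ring A = C-1 to C-5 and C-10, ring B = C-5 to C-10; α is the face of the C-1 oxygen, β the face of the C-10 methyl.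
- Metal enolates and alkoxides, boron-bound species, halonium ions and activated esters are described in the Why lines and are not numbered; neutral intermediates that build up in the flask are numbered.
- Diisopropyl allylboronate, tributyl(vinyl)stannane and the stabilised ylide are taken as purchasable reagents.

**Step 1**
Reactants: 1 (S)-(+)-carvone
Product: 2 (5S,6R)-2,6-dimethyl-5-(prop-1-en-2-yl)cyclohex-2-en-1-one (trans-6-methylcarvone)
Conditions: LiN(iPr)2, THF, −78 °C; MeI, −78 → 0 °C
Reagents that add atoms: iodomethane, CI
Why: Kinetic deprotonation gives the α′-enolate, which is methylated anti to the neighbouring isopropenyl group (enolate alkylation), and the minor cis epimer is harmless because this carbon becomes sp2 in step 7.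

**Step 2**
Reactants: 2 trans-6-methylcarvone
Product: 5 (5S,6R)-5-hydroxy-2,6-dimethylcyclohex-2-en-1-one, via methoxy hydroperoxide 3 (not isolated), via acetoxy enone 4 (not isolated)
Conditions: O3, CH2Cl2/MeOH, −78 °C; Ac2O, Et3N, DMAP, −78 → 23 °C; then K2CO3 (cat.), MeOH, 0 °C
Reagents that add atoms: ozone, [O-][O+]=O; methanol, CO (its atoms stay only in 3 and 4)
Why: Ozone cleaves only the electron-rich isopropenyl alkene, the acetylated α-methoxy hydroperoxide undergoes Criegee rearrangement in which the ring carbon migrates to the ozone-derived oxygen with retention of configuration, and mild methanolysis frees the alcohol, so the bought stereocentre becomes the C-1 carbinol.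

**Step 3**
Reactants: 5 hydroxy enone
Product: 6 (1S,2R,3R)-2,4-dimethyl-3-(prop-2-en-1-yl)cyclohex-4-ene-1,3-diol
Conditions: allylB(OiPr)2, Et3N, CH2Cl2, −78 → 23 °C; aqueous work-up
Reagents that add atoms: diisopropyl allylboronate, C=CCB(OC(C)C)OC(C)C
Why: The free hydroxyl exchanges onto boron and the allyl group is then delivered through a chair-like transition state to the ketone face syn to that oxygen (hydroxyl-directed 1,2-allylboration), which sets the tertiary carbinol with allyl cis to the secondary OH.

**Step 4**
Reactants: 7 dimethyl but-2-ynedioate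
Product: 8 4-methoxy-4-oxobut-2-ynoic acid
Conditions: KOH (1.0 equiv), MeOH, 0 °C; then aqueous HCl
Reagents that add atoms: potassium hydroxide, [K+].[OH-]
Why: Saponification of one of two equivalent activated esters stops at the sparingly soluble potassium half-ester salt (monohydrolysis), and no stereocentre is involved.

**Step 5**
Reactants: 6 diol; 8 4-methoxy-4-oxobut-2-ynoic acid
Product: 9 (1S,2R,3R)-3-hydroxy-2,4-dimethyl-3-(prop-2-en-1-yl)cyclohex-4-en-1-yl methyl but-2-ynedioate
Conditions: DCC, CH2Cl2, −20 → 0 °C
Reagents that add atoms: none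
Why: Carbodiimide esterification acylates only the secondary alcohol because the tertiary allylic alcohol is too hindered, which installs the dienophile tether and at the same time masks this hydroxyl.

**Step 6**
Reactants: 9 tethered tertiary allylic alcohol
Product: 10 methyl (1S,2R,4S,5S)-5-chloro-2,4-dimethyl-3-oxo-4-(prop-2-en-1-yl)cyclohexyl but-2-ynedioate
Conditions: NCS, HFIP/CH2Cl2, −20 °C
Reagents that add atoms: N-chlorosuccinimide, O=C1CCC(=O)N1Cl
Why: The chloronium ion formed on the trisubstituted ring alkene anti to the allyl group is opened by a stereospecific 1,2-allyl shift from the carbinol carbon (halonium-induced semipinacol rearrangement), so chlorine and allyl add anti across the former alkene and C-3 (Cl β) and C-4 (allyl α, methyl β) are both fixed by the carbinol configuration.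

**Step 7**
Reactants: 10 β-chloro ketone
Product: 11 ring A enol triflate (C-5 triflate on the C-5/C-10 alkene; 1α-ester, 3β-Cl, 4α-allyl, 4β-Me)
Conditions: Tf2O, 2,6-di-tert-butyl-4-methylpyridine, CH2Cl2, 0 → 23 °C
Reagents that add atoms: trifluoromethanesulfonic anhydride, O=S(=O)(OS(=O)(=O)C(F)(F)F)C(F)(F)F
Why: O-triflation of the ketone followed by loss of the only α-proton (at C-10) gives the tetrasubstituted enol triflate under non-nucleophilic conditions that spare the ynoate and the β-acyloxy group (enol triflate formation), and the C-10 stereocentre is erased.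

**Step 8**
Reactants: 11 enol triflate
Product: 13 tricyclic Δ5,Δ8 lactone ester (C-11 lactone to O-1α; 8-CO2Me; 3β-Cl, 4α-allyl, 4β-Me, 10β-Me), via vinyl diene 12 (not isolated)
Conditions: Bu3SnCH=CH2, Pd2(dba)3 (cat.), AsPh3, CuCl (cat.), LiCl, NMP, 50 °C; then PhMe, 120 °C
Reagents that add atoms: tributyl(vinyl)stannane, C=C[Sn](CCCC)(CCCC)CCCC
Why: Stille coupling gives the 2-methyl-1-vinylcyclohexene, whose tethered ynoate then adds in an intramolecular Diels–Alder reaction in which the three-atom ester tether can only close a cis-fused γ-lactone, so the new bond to C-10 forms on the face of the C-1 oxygen (methyl β) with the lactone carbonyl on C-9 and the methyl ester on C-8.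

**Step 9**
Reactants: 13 Diels–Alder lactone
Product: 15 aldehyde (4α-CH2CHO in place of allyl), via diol 14 (not isolated)
Conditions: OsO4 (cat.), NaIO4, 2,6-lutidine, dioxane/H2O, 23 °C
Reagents that add atoms: osmium tetroxide, O=[Os](=O)(=O)=O; sodium periodate, [Na+].[O-][I](=O)(=O)=O
Why: Lemieux–Johnson cleavage attacks only the unhindered terminal alkene, because the C-5/C-6 alkene is flanked by two quaternary carbons and the C-8/C-9 alkene is electron-poor, and no stereocentre is touched.

**Step 10**
Reactants: 15 aldehyde
Product: 16 trans-fused aldehyde (5α-H, Δ8 lactone ester)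
Conditions: H2 (1 atm), Pd/C, EtOAc, 23 °C
Reagents that add atoms: none
Why: Catalytic hydrogenation delivers hydrogen to the C-5/C-6 alkene from the α face, opposite the axial methyl groups on C-4 and C-10, which gives the trans ring fusion while the tetrasubstituted conjugated alkene, the aldehyde and the secondary chloride survive.

**Step 11**
Reactants: 16 aldehyde
Product: 17 E-enone (4α-CH2CH=CHC(O)CH3)
Conditions: Ph3P=CHC(O)CH3, PhMe, 80 °C
Reagents that add atoms: 1-(triphenylphosphoranylidene)propan-2-one, CC(=O)C=P(c1ccccc1)(c1ccccc1)c1ccccc1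
Why: The stabilised ylide reacts only with the aldehyde and gives the E-alkene (Wittig olefination).

**Step 12**
Reactants: 17 enone
Product: 18 tertiary alcohol lactone ester (complete side chain)
Conditions: MeMgBr, LaCl3·2LiCl (cat.), THF, −78 °C; aqueous NH4Cl
Reagents that add atoms: methylmagnesium bromide, C[Mg]Br
Why: Lanthanum-promoted 1,2-addition of the Grignard reagent to the methyl ketone is much faster than attack on the lactone or the ester at −78 °C (Grignard addition), and no stereocentre is formed.

**Step 13**
Reactants: 18 lactone ester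
Product: 19 lactol (C-11 hemiacetal; anomers)
Conditions: i-Bu2AlH (2.2 equiv), CH2Cl2, −78 °C; aqueous KNaC4H4O6
Reagents that add atoms: none
Why: After the tertiary alcohol is deprotonated, the strained alkylidene γ-lactone is reduced to its lactol faster than the hindered conjugated methyl ester at −78 °C (partial lactone reduction), and the hemiacetal centre is of no consequence.

**Step 14**
Reactants: 19 lactol
Product: 20 target CNP0167913.1 (1α-OH, 3β-Cl, 4α-side chain, 4β-Me, 5α-H, 9β-CHO, 10β-Me)
Conditions: LiN(SiMe3)2 (3.5 equiv), THF, −78 °C; then AcOH, −78 °C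
Reagents that add atoms: none
Why: Base opens the lactolate to the alkoxy enal and removes a γ-proton at C-7, and kinetic protonation of the dienolate at its α-carbon C-9 from the α face, axial and opposite the C-10 methyl (deconjugative protonation), leaves the alkene conjugated to the ester only and gives the 9β-formyl epimer, which is the target.

**Compound list**

1 | (S)-(+)-carvone, (5S)-2-methyl-5-(prop-1-en-2-yl)cyclohex-2-en-1-one | CC1=CC[C@@H](CC1=O)C(C)=C | starting material
2 | (5S,6R)-2,6-dimethyl-5-(prop-1-en-2-yl)cyclohex-2-en-1-one | O=C1C(C)=CC[C@H](C(C)=C)[C@H]1C | intermediate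
3 | (5S,6R)-5-(1-hydroperoxy-1-methoxyethyl)-2,6-dimethylcyclohex-2-en-1-one (epimers at the peroxy carbon) | O=C1C(C)=CC[C@H](C(C)(OC)OO)[C@H]1C | intermediate
4 | (1S,2R)-2,4-dimethyl-3-oxocyclohex-4-en-1-yl acetate | O=C1C(C)=CC[C@H](OC(C)=O)[C@H]1C | intermediate
5 | (5S,6R)-5-hydroxy-2,6-dimethylcyclohex-2-en-1-one | O=C1C(C)=CC[C@H](O)[C@H]1C | intermediate
6 | (1S,2R,3R)-2,4-dimethyl-3-(prop-2-en-1-yl)cyclohex-4-ene-1,3-diol (allyl cis to the secondary OH) | O[C@@]1(CC=C)C(C)=CC[C@H](O)[C@H]1C | intermediate
7 | dimethyl but-2-ynedioate | COC(=O)C#CC(=O)OC | starting material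
8 | 4-methoxy-4-oxobut-2-ynoic acid | COC(=O)C#CC(=O)O | intermediate
9 | (1S,2R,3R)-3-hydroxy-2,4-dimethyl-3-(prop-2-en-1-yl)cyclohex-4-en-1-yl methyl but-2-ynedioate | O[C@@]1(CC=C)C(C)=CC[C@H](OC(=O)C#CC(=O)OC)[C@H]1C | intermediate
10 | methyl (1S,2R,4S,5S)-5-chloro-2,4-dimethyl-3-oxo-4-(prop-2-en-1-yl)cyclohexyl but-2-ynedioate | O=C1[C@](C)(CC=C)[C@@H](Cl)C[C@H](OC(=O)C#CC(=O)OC)[C@H]1C | intermediate
11 | ring A enol triflate: C-5 triflate, C-5/C-10 alkene, 1α-(4-methoxy-4-oxobut-2-ynoyl)oxy, 3β-Cl, 4α-allyl, 4β-Me | CC1=C(OS(=O)(=O)C(F)(F)F)[C@](C)(CC=C)[C@@H](Cl)C[C@@H]1OC(=O)C#CC(=O)OC | intermediate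
12 | ring A vinyl diene: as 11 with CH=CH2 on C-5 | CC1=C(C=C)[C@](C)(CC=C)[C@@H](Cl)C[C@@H]1OC(=O)C#CC(=O)OC | intermediate
13 | tricyclic Δ5,Δ8 lactone ester: C-11 lactone to O-1α, 8-CO2Me, 3β-Cl, 4α-allyl, 4β-Me, 10β-Me | COC(=O)C1=C2C(=O)O[C@H]3C[C@H](Cl)[C@@](C)(CC=C)C(=CC1)[C@@]23C | intermediate
14 | diol of 13: 4α-(2,3-dihydroxypropyl) (epimers) | COC(=O)C1=C2C(=O)O[C@H]3C[C@H](Cl)[C@@](C)(CC(O)CO)C(=CC1)[C@@]23C | intermediate
15 | aldehyde: 4α-(2-oxoethyl), Δ5,Δ8 lactone ester | COC(=O)C1=C2C(=O)O[C@H]3C[C@H](Cl)[C@@](C)(CC=O)C(=CC1)[C@@]23C | intermediate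
16 | trans-fused aldehyde: 5α-H, Δ8 lactone ester | COC(=O)C1=C2C(=O)O[C@H]3C[C@H](Cl)[C@@](C)(CC=O)[C@H](CC1)[C@@]23C | intermediate
17 | E-enone: 4α-[(E)-4-oxopent-2-enyl] | COC(=O)C1=C2C(=O)O[C@H]3C[C@H](Cl)[C@@](C)(C/C=C/C(C)=O)[C@H](CC1)[C@@]23C | intermediate
18 | tertiary alcohol: 4α-[(E)-4-hydroxy-4-methylpent-2-enyl], Δ8 lactone ester | COC(=O)C1=C2C(=O)O[C@H]3C[C@H](Cl)[C@@](C)(C/C=C/C(C)(C)O)[C@H](CC1)[C@@]23C | intermediate
19 | lactol of 18 (C-11 hemiacetal, anomers) | COC(=O)C1=C2C(O)O[C@H]3C[C@H](Cl)[C@@](C)(C/C=C/C(C)(C)O)[C@H](CC1)[C@@]23C | intermediate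
20 | CNP0167913.1 | COC(=O)C1=CC[C@H]2[C@](C)(C/C=C/C(C)(C)O)[C@@H](Cl)C[C@H](O)[C@]2(C)[C@H]1C=O | target

**Step count**

Total: 14 steps. Longest linear sequence: 13 steps (steps 1–3 and 5–14 from carvone); step 4 makes the tether acid.

**Three steps most likely to fail**

Step 3, the hydroxyl-directed allylation. The risk is undirected addition anti to the hydroxyl, or β-elimination of the hydroxy ketone towards 2,6-dimethylphenol. The fallback sets out from 5 and comes back at 6. Compound 5 is silylated with allyl(chloro)dimethylsilane and imidazole to give the allyldimethylsilyl ether F1. TiCl4 in CH2Cl2 at −78 °C then triggers allyl transfer from the silicon tether to the carbonyl face that carries the oxygen (tethered Hosomi–Sakurai allylation), and aqueous work-up removes silicon to give 6.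

Step 6, the chloronium-induced allyl shift. The risks are chlorination of the terminal alkene, capture of the chloronium ion by the free tertiary hydroxyl (chloro-epoxide), or ionisation of the allylic alcohol. The fallback sets out from 9 and comes back at 10. The tertiary alcohol is converted with Me3SiOTf and 2,6-lutidine into the trimethylsilyl ether F2. Treatment with 1,3-dichloro-5,5-dimethylhydantoin in CH2Cl2 then runs the rearrangement as a silyl-terminated semipinacol: the oxygen can no longer close an epoxide, and the silyloxy cation formed after the 1,2-allyl shift loses silicon to give 10.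

Step 8, the Stille coupling and ester-tethered cycloaddition. The risks are damage to the ynoate under palladium/tin conditions and a slow cycloaddition, because the ester must adopt its disfavoured conformation and the diene terminus is fully substituted. The fallback sets out from 11 and comes back at 13, and keeps the cycloaddition but changes the tether.
- The ynoate ester of 11 is cleaved with LiOH in THF/H2O at 0 °C to give the hydroxy enol triflate F3.
- Stille coupling of F3 with tributyl(vinyl)stannane under the step 8 conditions gives the dienol F4.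
- Commercial methyl 4-hydroxybut-2-ynoate is oxidised with MnO2 to methyl 4-oxobut-2-ynoate F5.
- F4 and F5 in toluene at 60–80 °C form a hemiacetal in situ, which undergoes the intramolecular Diels–Alder reaction through a more flexible sp3 tether and gives the allyl lactol F6 with the same facial and regiochemical outcome.
- Oxidation of F6 with MnO2 gives lactone 13.

**Further compounds**

F1 | step 3 | allyldimethylsilyl ether of 5 | O=C1C(C)=CC[C@H](O[Si](C)(C)CC=C)[C@H]1C
F2 | step 6 | trimethylsilyl ether of 9 | C[Si](C)(C)O[C@@]1(CC=C)C(C)=CC[C@H](OC(=O)C#CC(=O)OC)[C@H]1C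
F3 | step 8 | hydroxy enol triflate (11 without the ynoate ester) | CC1=C(OS(=O)(=O)C(F)(F)F)[C@](C)(CC=C)[C@@H](Cl)C[C@@H]1O
F4 | step 8 | ring A dienol (C-5 vinyl, free 1α-OH) | CC1=C(C=C)[C@](C)(CC=C)[C@@H](Cl)C[C@@H]1O
F5 | step 8 | methyl 4-oxobut-2-ynoate | COC(=O)C#CC=O
F6 | step 8 | allyl lactol (Δ5,Δ8 Diels–Alder adduct, C-11 hemiacetal) | COC(=O)C1=C2C(O)O[C@H]3C[C@H](Cl)[C@@](C)(CC=C)C(=CC1)[C@@]23C
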